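The leftover that held my attention was the part of the ochre charge the readings leave unaccounted for: at 60.0 s Z stood at 2.0%, so 98.0% of the X had either stayed X or gone somewhere unseen. I had to choose the charge for the next run, the one giving the most Z at the end.

common to all: D 0.071 µM

| flask | X | remark | time |
|---|---|---|---|
| amber | 0.015 M | run made earlier |  |
| teal | 0.032 M | run made earlier |  |
| ochre | 0.076 M | run made earlier |  |
| theta | 0.012 M |  | 2.0 min |
| eta | 0.025 M |  | 2.0 min |
| delta | 0.050 M |  | 2.0 min |
| alpha | 0.10 M |  | 2.0 min |

| run | time / s | Z / % |
|---|---|---|
| amber | 12.0 | 12.4 |
| amber | 25.0 | 22.6 |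
| amber | 40.0 | 32.2 |
| amber | 50.0 | 38.3 |
| amber | 60.0 | 44.3 |
| teal | 10.0 | 3.0 |
| teal | 15.0 | 5.5 |
| teal | 30.0 | 8.6 |
| teal | 40.0 | 10.0 |
| teal | 60.0 | 13.4 |
| ochre | 10.0 | 1.2 |
| ochre | 15.0 | 1.6 |
| ochre | 30.0 | 1.0 |
| ochre | 40.0 | 1.6 |
| ochre | 60.0 | 2.0 |

(standard deviation of a reading: 0.5 percentage points)

- the numbers in the tables scatter with a standard deviation of 0.5 percentage points
- "hardly changes" means that all values lie within two and a half points (for a concentration: within two and a half percent of the largest)

* [Z] at the end for theta, eta, delta, alpha, in this order
* the shape of the row from first to last (falls, then rises / rises, then falls / rises all the way / falls all the way / hardly changes)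

From 10.0 s onward, ochre's readings of Z lay between 1.0% and 2.0%, with a mean of 1.48%, and against a scatter of 0.5 percentage points I could not tell whether that spread hid a slow climb. I called this reading the ceiling share: the fraction of the ochre charge that is Z once making and loss of Z balance, a steady state. I supposed that Z was made at a steady pace, with D charged at 0.071 µM, and lost in proportion to Z and to the X present. The Z held at the ceiling then varies inversely with the X present. So a flask's ceiling, as a fraction of its own charge, is the ceiling share times the square of ochre's charge over that flask's charge, divided by the fraction still X.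

Teal let me estimate how fast X goes. If teal was at its ceiling at 60.0 s, its 13.4% means that 62.3% of its charge was still X. At that pace, a charge of 0.0241 M would just empty by the end, close to eta's 0.025 M. Theta holds less than that, and delta and alpha hold more. With the X I expected them to keep, their ceilings came to 6.61% for delta and 1.13% for alpha. Eta, on falling to theta's charge, meets the ceiling theta started under and still has X to work with, so I chose eta and expected the row to rise, then fall.

The forecast gave 0.0108 M, 0.0095 M, 0.0045 M and 0.002 M, a row that falls all the way, judging that “the row most likely falls throughout”.

The flasks gave 0.00737 M, 0.00877 M, 0.00521 M and 0.00161 M: the row rises, then falls.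

    X + D ⇌ J (K = 580 /M, k = 5.30 × 10⁷ /M/s)
    J → D + Z (k = 2900 /s)
    X + Z → L (k = 2.20 /M/s)

Eta ended with 0.30% of its charge still X. Alpha ended with 53.3% still X, which puts its ceiling at 1.60% of its charge, and its Z stood at 1.61%.

The readings were generated by integration with made-up constants; the scatter is artificial.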